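The synthesis rests on opening the pyrrole ring of the 5-hydroxyindole at N1–C2 and cutting the bond from its C3 to the hexasubstituted central benzene ring. Since this C3 carries both the C2 neighbour and the central ring, an ortho-alkynyl trifluoroacetanilide can deliver nitrogen to one alkyne carbon and receive the aryl group at the other during one turnover of palladium. Aryl iodide activation, anti-aminopalladation and reductive elimination thus build the pyrrole ring and the hindered biaryl bond in one operation. The precursors are N-Boc 3-(4-iodo-2,3,5,6-tetramethoxyphenyl)-5-methoxyindole and the triethylsilyl-capped alkynyl trifluoroacetanilide of 4-benzyloxyaniline; one acid treatment and a hydrogenolysis finish the route.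

Key step: step 8

Remark on the chemistry: the N-trifluoroacetyl group of the first-formed indole 15 is assumed to be hydrolysed by carbonate and water during reaction and work-up. The target has no stereocentre and, the central ring being symmetric about both biaryl axes, no stereoaxis to control.

Step 1
Reactants: 1 4-(benzyloxy)aniline
Product: 2 4-(benzyloxy)-2-iodoaniline
Conditions: BnMe3N+ ICl2− (1.0 equiv), NaHCO3, CH2Cl2/MeOH (2:1), 0 °C → rt
Reagents that add atoms: benzyltrimethylammonium dichloroiodate, C[N+](C)(C)Cc1ccccc1.Cl[I-]Cl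
Why: Electrophilic aromatic iodination; the amino group is the strongest activator and its para position is occupied, so the mild dichloroiodate should iodinate once ortho to nitrogen while bicarbonate keeps the aniline unprotonated.

Step 2
Reactants: 2 4-(benzyloxy)-2-iodoaniline; 3 (triethylsilyl)acetylene
Product: 4 4-(benzyloxy)-2-[(triethylsilyl)ethynyl]aniline
Conditions: PdCl2(PPh3)2 (2 mol %), CuI (4 mol %), Et3N, THF, rt
Reagents that add atoms: none
Why: Sonogashira coupling of an aryl iodide with a terminal alkyne proceeds at room temperature beside a free ortho-amino group, and the triethylsilyl cap prevents a second coupling.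

Step 3
Reactants: 4 4-(benzyloxy)-2-[(triethylsilyl)ethynyl]aniline
Product: 5 N-{4-(benzyloxy)-2-[(triethylsilyl)ethynyl]phenyl}-2,2,2-trifluoroacetamide
Conditions: TFAA (1.2 equiv), pyridine (1.5 equiv), CH2Cl2, 0 °C
Reagents that add atoms: trifluoroacetic anhydride, O=C(OC(=O)C(F)(F)F)C(F)(F)F
Why: N-acylation of the aniline gives the acidic N–H trifluoroacetamide needed as the nitrogen nucleophile; the silyl alkyne and the benzyl ether are inert.

Step 4
Reactants: 6 1,2,4,5-tetramethoxybenzene
Product: 8 1,4-diiodo-2,3,5,6-tetramethoxybenzene, via dilithio arene 7 (not isolated)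
Conditions: n-BuLi (2.5 equiv), TMEDA (2.5 equiv), Et2O, 0 °C → rt; then I2 (3 equiv) in THF, −78 °C → rt; aq. Na2S2O3
Reagents that add atoms: iodine, [I][I]
Why: Directed ortho-metalation; each of the two ring hydrogens is flanked by two methoxy groups, so n-BuLi/TMEDA should remove both, and iodinolysis of the dianion can give only the para-diiodide.

Step 5
Reactants: 9 5-methoxyindole
Product: 10 3-iodo-5-methoxy-1H-indole
Conditions: I2 (1.05 equiv), KOH (2.5 equiv), DMF, rt; aq. Na2S2O3; used crude
Reagents that add atoms: iodine, [I][I]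
Why: Electrophilic iodination of the indolyl anion occurs at C3, the most nucleophilic carbon of the indole.

Step 6
Reactants: 10 3-iodo-5-methoxy-1H-indole
Product: 11 tert-butyl 3-iodo-5-methoxyindole-1-carboxylate
Conditions: Boc2O (1.2 equiv), DMAP (0.1 equiv), CH2Cl2, rt
Reagents that add atoms: di-tert-butyl dicarbonate, CC(C)(C)OC(=O)OC(=O)OC(C)(C)C
Why: DMAP-catalysed N-acylation gives the carbamate, which stabilises the 3-iodoindole and masks the N–H for the organometallic and basic steps that follow.

Step 7
Reactants: 8 1,4-diiodo-2,3,5,6-tetramethoxybenzene; 11 tert-butyl 3-iodo-5-methoxyindole-1-carboxylate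
Product: 14 tert-butyl 3-(4-iodo-2,3,5,6-tetramethoxyphenyl)-5-methoxyindole-1-carboxylate, via arylmagnesium chloride 12 (not isolated), via arylzinc chloride 13 (not isolated)
Conditions: 8 (1.3 equiv), i-PrMgCl·LiCl (1.3 equiv), THF, −20 → 0 °C; ZnCl2 (1.4 equiv), 0 °C → rt; then 11 (1.0 equiv), Pd(PPh3)4 (5 mol %), THF, 55 °C
Reagents that add atoms: none
Why: Iodine–magnesium exchange should stop after one exchange because the arylmagnesium formed is too electron-rich to exchange again, and after transmetalation to zinc the Negishi coupling should be chemoselective, since zerovalent palladium inserts far faster into the unhindered C3–I bond of 11 than into a C–I bond flanked by two methoxy groups, whose coupling with 13 would require a tetra-ortho-substituted biaryl.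

Step 8
Reactants: 14 tert-butyl 3-(4-iodo-2,3,5,6-tetramethoxyphenyl)-5-methoxyindole-1-carboxylate; 5 N-{4-(benzyloxy)-2-[(triethylsilyl)ethynyl]phenyl}-2,2,2-trifluoroacetamide
Product: 16 tert-butyl 3-{4-[5-(benzyloxy)-2-(triethylsilyl)-1H-indol-3-yl]-2,3,5,6-tetramethoxyphenyl}-5-methoxyindole-1-carboxylate, via N-trifluoroacetyl indole 15 (not isolated)
Conditions: 5 (1.5 equiv), Pd(PPh3)4 (10 mol %), Cs2CO3 (3 equiv), anhydrous MeCN, 90 °C, sealed tube; aq. NaHCO3 work-up
Reagents that add atoms: none
Why: Zerovalent palladium inserts into the C–I bond of 14 to give a divalent arylpalladium iodide that binds the alkyne of 5; the cesium amidate then attacks the coordinated alkyne on the face opposite the metal (anti-aminopalladation), forming N1–C2 and a C3-palladated indole, and reductive elimination forms the C3–aryl bond and returns zerovalent palladium. The closest known reaction type is the palladium-catalysed aminopalladation and reductive elimination of 2-alkynyl trifluoroacetanilides with aryl halides to give 3-arylindoles (Cacchi indole synthesis). The pyrrole ring closes in the 5-endo-dig mode, the only cyclisation open to an ortho nitrogen/alkyne pair, so nitrogen must go to the silyl-bearing carbon and the aryl group to C3; no stereocentre is formed. The step needs coupling through the alkyne and not at its terminus, which the triethylsilyl cap secures, and the single C–I bond of 14 leaves only one site for oxidative addition. The two ortho methoxy groups hinder intermolecular steps but not the reductive elimination, which takes place inside the complex assembled by the ring closure and is favoured by steric relief. The labile N-trifluoroacetyl group of 15 is cleaved by carbonate and water to leave the N–H indole 16, while benzyl ether, carbamate and aryl methyl ethers are inert.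

Step 9
Reactants: 16 tert-butyl 3-{4-[5-(benzyloxy)-2-(triethylsilyl)-1H-indol-3-yl]-2,3,5,6-tetramethoxyphenyl}-5-methoxyindole-1-carboxylate
Product: 17 5-(benzyloxy)-3-[2,3,5,6-tetramethoxy-4-(5-methoxy-1H-indol-3-yl)phenyl]-1H-indole
Conditions: TFA/CH2Cl2 (1:3), H2O (5 equiv), 0 °C → rt; aq. NaHCO3
Reagents that add atoms: none
Why: Acidolysis cleaves the tert-butyl carbamate, and ipso-protonation at C2 of the silylindole gives a cation stabilised by the β-silicon effect that loses silicon (protodesilylation), while water traps the tert-butyl cation; benzyl and methyl ethers are stable to dilute TFA at room temperature.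

Step 10
Reactants: 17 5-(benzyloxy)-3-[2,3,5,6-tetramethoxy-4-(5-methoxy-1H-indol-3-yl)phenyl]-1H-indole
Product: 18 3-[2,3,5,6-tetramethoxy-4-(5-methoxy-1H-indol-3-yl)phenyl]-1H-indol-5-ol (CNP0244913.0)
Conditions: H2 (1 atm), 10% Pd/C, EtOAc/MeOH (1:1), rt
Reagents that add atoms: none
Why: Hydrogenolysis of the benzyl aryl ether on palladium is selective; indoles and aryl methyl ethers are not reduced at one atmosphere under neutral conditions.

Compound list
1 | 4-(benzyloxy)aniline | Nc1ccc(OCc2ccccc2)cc1 | starting material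
2 | 4-(benzyloxy)-2-iodoaniline | Nc1ccc(OCc2ccccc2)cc1I | intermediate
3 | (triethylsilyl)acetylene | C#C[Si](CC)(CC)CC | starting material
4 | 4-(benzyloxy)-2-[(triethylsilyl)ethynyl]aniline | Nc1ccc(OCc2ccccc2)cc1C#C[Si](CC)(CC)CC | intermediate
5 | N-{4-(benzyloxy)-2-[(triethylsilyl)ethynyl]phenyl}-2,2,2-trifluoroacetamide | O=C(Nc1ccc(OCc2ccccc2)cc1C#C[Si](CC)(CC)CC)C(F)(F)F | intermediate
6 | 1,2,4,5-tetramethoxybenzene | COc1cc(OC)c(OC)cc1OC | starting material
7 | 3,6-dilithio-1,2,4,5-tetramethoxybenzene | [Li]c1c(OC)c(OC)c([Li])c(OC)c1OC | intermediate (not isolated)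
8 | 1,4-diiodo-2,3,5,6-tetramethoxybenzene | COc1c(I)c(OC)c(OC)c(I)c1OC | intermediate
9 | 5-methoxyindole | COc1ccc2[nH]ccc2c1 | starting material
10 | 3-iodo-5-methoxy-1H-indole | COc1ccc2[nH]cc(I)c2c1 | intermediate
11 | tert-butyl 3-iodo-5-methoxyindole-1-carboxylate | COc1ccc2c(c1)c(I)cn2C(=O)OC(C)(C)C | intermediate
12 | (4-iodo-2,3,5,6-tetramethoxyphenyl)magnesium chloride (LiCl complex) | COc1c(I)c(OC)c(OC)c([Mg]Cl)c1OC | intermediate (not isolated)
13 | (4-iodo-2,3,5,6-tetramethoxyphenyl)zinc chloride | COc1c(I)c(OC)c(OC)c([Zn]Cl)c1OC | intermediate (not isolated)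
14 | tert-butyl 3-(4-iodo-2,3,5,6-tetramethoxyphenyl)-5-methoxyindole-1-carboxylate | COc1ccc2c(c1)c(cn2C(=O)OC(C)(C)C)-c1c(OC)c(OC)c(I)c(OC)c1OC | intermediate
15 | tert-butyl 3-{4-[5-(benzyloxy)-2-(triethylsilyl)-1-(trifluoroacetyl)indol-3-yl]-2,3,5,6-tetramethoxyphenyl}-5-methoxyindole-1-carboxylate | COc1ccc2c(c1)c(cn2C(=O)OC(C)(C)C)-c1c(OC)c(OC)c(-c2c([Si](CC)(CC)CC)n(C(=O)C(F)(F)F)c3ccc(OCc4ccccc4)cc23)c(OC)c1OC | intermediate (not isolated)
16 | tert-butyl 3-{4-[5-(benzyloxy)-2-(triethylsilyl)-1H-indol-3-yl]-2,3,5,6-tetramethoxyphenyl}-5-methoxyindole-1-carboxylate | COc1ccc2c(c1)c(cn2C(=O)OC(C)(C)C)-c1c(OC)c(OC)c(-c2c([Si](CC)(CC)CC)[nH]c3ccc(OCc4ccccc4)cc23)c(OC)c1OC | intermediate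
17 | 5-(benzyloxy)-3-[2,3,5,6-tetramethoxy-4-(5-methoxy-1H-indol-3-yl)phenyl]-1H-indole | COc1ccc2[nH]cc(-c3c(OC)c(OC)c(-c4c[nH]c5ccc(OCc6ccccc6)cc45)c(OC)c3OC)c2c1 | intermediate
18 | 3-[2,3,5,6-tetramethoxy-4-(5-methoxy-1H-indol-3-yl)phenyl]-1H-indol-5-ol | COc1ccc2[nH]cc(-c3c(OC)c(OC)c(-c4c[nH]c5ccc(O)cc45)c(OC)c3OC)c2c1 | target

Total step count: 10.
Longest linear sequence: 6 steps (steps 5, 6, 7, 8, 9, 10 from 5-methoxyindole 9; equally steps 1, 2, 3, 8, 9, 10 from aniline 1).

Steps most likely to fail

1. Step 8. The hindered arylpalladium iodide may engage the silyl alkyne too slowly. Palladium-free, base-induced cyclisation of 5 to a 3-unsubstituted indole, hydrodeiodination of 14, or premature loss of the silyl cap followed by alkynylation could then outrun the cascade. The fallback sets out from 14 and returns at 17, bringing in the second indole preformed. Commercial 5-(benzyloxy)-1H-indole F1 would be iodinated at C3 (I2, KOH, DMF) to 5-(benzyloxy)-3-iodo-1H-indole F2 and protected (Boc2O, DMAP, CH2Cl2) as tert-butyl 5-(benzyloxy)-3-iodoindole-1-carboxylate F3. Borylation (PdCl2(dppf), pinacolborane, Et3N, dioxane, 80 °C) should give tert-butyl 5-(benzyloxy)-3-(4,4,5,5-tetramethyl-1,3,2-dioxaborolan-2-yl)indole-1-carboxylate F4. Suzuki–Miyaura coupling of F4 with 14 (Pd(OAc)2, SPhos, K3PO4, toluene/H2O, 90 °C) should give tert-butyl 5-(benzyloxy)-3-{4-[1-(tert-butoxycarbonyl)-5-methoxyindol-3-yl]-2,3,5,6-tetramethoxyphenyl}indole-1-carboxylate F5. TFA/CH2Cl2/H2O at room temperature then removes both carbamates and rejoins the route at 17.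

2. Step 7. The iodine–magnesium exchange may be incomplete or go twice, and transmetalation of the doubly ortho-substituted arylzinc may be slow. That would leave time for palladium to insert into the C–I bond of the zinc reagent or of the product, causing oligomerisation or hydrodeiodination. The fallback sets out from 11 and returns at 14 with the polarity reversed. Borylation of 11 (PdCl2(dppf), pinacolborane, Et3N, dioxane, 80 °C) should give tert-butyl 5-methoxy-3-(4,4,5,5-tetramethyl-1,3,2-dioxaborolan-2-yl)indole-1-carboxylate F6. Suzuki–Miyaura coupling of F6 with a threefold excess of diiodide 8 (Pd(OAc)2, SPhos, K3PO4, toluene/H2O, 80 °C) should give 14; the excess of 8 suppresses double arylation and is recovered.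

3. Step 4. The second deprotonation may be incomplete, so that the iodine quench leaves mono-iodinated material that is hard to separate from 8. The fallback sets out from 6 and returns at 8 through 7, replacing deprotonation by halogen–metal exchange. Electrophilic dibromination of 6 (Br2, 2.2 equiv, CH2Cl2, 0 °C), which has only two free positions, should give 1,4-dibromo-2,3,5,6-tetramethoxybenzene F7. Double bromine–lithium exchange (t-BuLi, 4.2 equiv, THF, −78 °C) regenerates dilithio arene 7, and the iodine quench gives 8.

Further compounds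
F1 | step 8 | 5-(benzyloxy)-1H-indole (purchased) | c1ccc(COc2ccc3[nH]ccc3c2)cc1
F2 | step 8 | 5-(benzyloxy)-3-iodo-1H-indole | Ic1c[nH]c2ccc(OCc3ccccc3)cc12
F3 | step 8 | tert-butyl 5-(benzyloxy)-3-iodoindole-1-carboxylate | CC(C)(C)OC(=O)n1cc(I)c2cc(OCc3ccccc3)ccc12
F4 | step 8 | tert-butyl 5-(benzyloxy)-3-(4,4,5,5-tetramethyl-1,3,2-dioxaborolan-2-yl)indole-1-carboxylate | CC(C)(C)OC(=O)n1cc(B2OC(C)(C)C(C)(C)O2)c2cc(OCc3ccccc3)ccc12
F5 | step 8 | tert-butyl 5-(benzyloxy)-3-{4-[1-(tert-butoxycarbonyl)-5-methoxyindol-3-yl]-2,3,5,6-tetramethoxyphenyl}indole-1-carboxylate | COc1ccc2c(c1)c(cn2C(=O)OC(C)(C)C)-c1c(OC)c(OC)c(-c2cn(C(=O)OC(C)(C)C)c3ccc(OCc4ccccc4)cc23)c(OC)c1OC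
F6 | step 7 | tert-butyl 5-methoxy-3-(4,4,5,5-tetramethyl-1,3,2-dioxaborolan-2-yl)indole-1-carboxylate | COc1ccc2c(c1)c(cn2C(=O)OC(C)(C)C)B1OC(C)(C)C(C)(C)O1
F7 | step 4 | 1,4-dibromo-2,3,5,6-tetramethoxybenzene | COc1c(Br)c(OC)c(OC)c(Br)c1OC
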